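## Structural features

- The target is a flat, achiral heptaphenol (C24H14O11) built from four benzene rings. Ring C is shared by a dibenzo-p-dioxin (with ring B) and a dibenzofuran (with ring D), and ring A hangs on ring B through a diaryl ether.
- All 24 carbons are aromatic and there is no stereocenter, so the whole problem is one of constitution.
- Ring B carries five oxygens (two dioxin oxygens, the ring A ether, two hydroxyls) and one hydrogen. Ring C carries three neighbouring oxygens (O-1 and O-2 in the dioxin, O-3 free) plus the furan oxygen. Ring D carries the furan oxygen and two hydroxyls on alternate carbons.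
- The free polyphenol is electron-rich and sensitive to air under base. While ring B still carries electron-withdrawing groups, an aryl group can migrate between two neighbouring phenol oxygens (Smiles rearrangement). The phenols therefore stay masked to the end, and the dioxin must be closed when ring B is no longer activated.
- The real difficulty is regiochemical. The dioxin can fuse in two orientations (ring A beside O-2 or beside O-1), and the three neighbouring oxygens of ring C have three different fates, so they must be distinguishable.
- The key step uses ring D. C5a–C6, C7–C8 and C9–C9a are three two-carbon units that each bear exactly one oxygen (furan oxygen on C5a, hydroxyls on C7 and C9), which is the pattern of three alkynyl ethers. The O–C4a=C9b unit of ring C is a three-atom tether that joins two of them, so the furan and ring D can form in one cyclotrimerization.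

## Logic of the disconnections

25 to 24. Five O–alkyl bonds are cut (two ethyl on ring D, methyl on O-3, two methyl on ring A). The heptaphenol is the most fragile compound of the route, so it is released last. The forward step must cleave alkyl aryl ethers and leave the diaryl ether, dioxin and furan alone.

24 to 23. The dioxin bond between O-2 and the brominated carbon of ring B is cut. With the O-1 bond already in place, O-2 can reach only that carbon, through a six-membered ring, so the orientation of the dioxin is locked. Ring B is electron-rich at this stage, so no aryl migration can scramble O-1 and O-2. The forward step is a copper-catalysed C–O coupling at a bromide flanked by two aryloxy groups.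

23 to 21. The two C–OH bonds of ring B are traced back to C–CHO bonds, and the free O-2 to its methoxymethyl ether. The formyl groups first activate the fluorides of ring B for substitution and then become the hydroxyls. The forward step needs a peracid that oxidizes the aldehydes faster than the electron-rich rings.

21 to 15 and 20. The diaryl ether bond between O-1 and ring B is cut. This is the convergent joint: a tricyclic phenol and a ring A–ring B fragment of similar size. O-1 is the only free hydroxyl of 15, so protection decides which oxygen attacks. The forward step asks a hindered phenoxide to displace a fluoride flanked by a formyl group and a bromine.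

20 to 18 and 19, 18 to 17, 17 to 16. The ring A ether bond, the C–Br bond and one C–CHO bond are cut in turn. 18 has a mirror plane, so either fluoride gives the same ether. The bromine can only enter between the two fluorines, which is where the dioxin bond needs it. 16 and 19 are purchased.

15 to 14. The benzyl group on O-1 is put back. Hydrogenolysis is the one deprotection that leaves the methoxymethyl, methyl and ethyl ethers untouched, so O-1 can be freed first.

14 to 13 and 9 (key step). Three C–C bonds are cut: C5a–C9a, C6–C7 and C8–C9. This opens the furan and ring D together and leaves a diyne plus a simple alkyne. All three oxygens of ring D arrive on alkyne carbons, so no C–O bond has to be made on ring D afterwards. The forward step must favour the crossed cycloaddition over homotrimerization and must orient 9 correctly.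

13 to 10, 10 to 8 and 9, 8 to 6 and 7. The terminal alkynyl ether is traced to a dichlorovinyl ether, the aryl–alkyne bond to a cross-coupling of an aryl iodide, and the dichlorovinyl ether to the phenol and 7. The coupling has to come before the butyllithium step, because the iodide would not survive it.

6 to 4, 4 to 3, 3 to 2, 2 to 1. The phenol oxygen is traced to a formyl group, the benzyl ether to a free hydroxyl, the iodine to a C–H bond ortho to that hydroxyl, and the methoxymethyl ether to the more acidic hydroxyl of 1. Three different protecting groups end up on three neighbouring oxygens and the iodine in a defined position, using only the innate reactivity of a cheap catechol aldehyde.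

## Other disconnections considered

Alternative 1: Ring B would be cut into a four-carbon squaric ester and a two-carbon 1-ethoxyvinyl unit.
- Forward step: the mixed squarate A2 takes up the vinyl nucleophile at the carbonyl next to the isopropoxy carbon, and silylation gives cyclobutenone A3. Heating opens A3 to a dienylketene, which closes by six-electron electrocyclization and tautomerizes to phenol A1.
- In its favour: all five oxygens of ring B are set in one ring-forming step, each differently masked, with ring A already attached. On ring B this is better than the chosen plan, which needs a bromine handle and two aldehyde-to-phenol oxidations.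
- Against it here: in A1 the two oxygens that become the dioxin are on ring B, so ring C would have to be a 1,2-dielectrophile. That means an electron-rich dihalodibenzofuran and a double copper coupling in which the pairing of two different oxygens with two different carbons is not controlled. The dibenzofuran is not addressed at all, and the vinyl nucleophile may displace the aryloxy group of A2 instead of adding to the carbonyl.
- Comparison: both plans build a polyoxygenated benzene from small oxygenated units by a metal-free or metal-mediated pericyclic sequence, so they are equal in concept. Alternative 1 is the better plan for ring B alone, and no better in step count once a route to rings C and D is added. It leaves the dioxin orientation open, which the chosen plan fixes.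

Alternative 2: The C9a–C9b bond and the furan O–C5a bond would be cut.
- Forward step: phloroglucinol A6 adds through carbon to quinone A5, and the neighbouring hydroquinone hydroxyl condenses onto a C–OH carbon of the new ring with loss of water, giving dibenzofuran A4.
- In its favour: one step from two cheap compounds, no metal, no protecting group, and the same oxygen pattern on rings C and D as in 14. On step economy for the tricycle it is clearly better than the chosen plan (one step against eight).
- Against it here: A4 comes from a symmetric quinone, so O-1 and O-3 are both methyl ethers and only the central O-2 is free. The target needs O-1 in the dioxin and O-3 as a late hydroxyl, and nothing in A4 tells them apart. Two ring D phenols would also need protection beside the free O-2. The adduct hydroquinone can be oxidized by A5, and A6 can react more than once.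
- Comparison: the tricycle is the same. The mechanism is polar (conjugate addition, dehydration) instead of metal-catalysed. Alternative 2 wins on length, and the chosen plan wins on the differentiation of the ring C oxygens, which decides the dioxin regiochemistry.

Alternative 3: One C–C bond of ring D would be cut, between the carbon that carries ring C and its carbonyl-derived neighbour.
- Forward step: the benzylic carbon of triketo ester A8 attacks the terminal ester carbon in a Claisen condensation and closes ring D as the 2-arylphloroglucinol A7. Removal of the benzyl group and dehydrative C–O closure would then give the furan.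
- In its favour: biomimetic, metal-free, inexpensive, and the three ring D oxygens arrive as carbonyl groups. On that point it is the equal of the chosen plan, since neither has to form a C–O bond on ring D from an arene.
- Against it here: A8 can also close by aldol condensation or by lactonization to a hydroxypyrone, and the required mode makes a benzylic carbon flanked by two ortho substituents the nucleophile. A7 has three free phenols and still lacks the furan, and ring C is again trimethoxylated with O-1 and O-3 alike.
- Comparison: the biaryl is the same and the mechanism is an enolate condensation instead of a cycloaddition. It forms one ring per step where the chosen key step forms two, and the count is longer once A8 and the furan closure are included.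

Key step: step 8

Remarks on the chemistry:
- The atom mapping of the cycloaddition was rechecked and needs no change. The alkynyl ether carbon on oxygen becomes C5a and its CH becomes C6. The alkyne 9 supplies C7 (with OEt) and C8. The aryl alkyne supplies C9 (with OEt) and C9a.
- What is changed is the masking of ring C. Three identical methyl ethers cannot be told apart later, so O-1 carries benzyl, O-2 methoxymethyl and O-3 methyl. The arene is then no longer symmetric, so the iodine is placed at the aldehyde stage, where a free hydroxyl directs it.
- Assumption: 1, 16, 19 and (3,5-diethoxyphenyl)boronic acid are purchased, and 9 is bought as a solution in hexanes.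

## Route

Step 1
Reactants: 1 3,4-dihydroxy-5-methoxybenzaldehyde
Product: 2 3-hydroxy-5-methoxy-4-(methoxymethoxy)benzaldehyde
Conditions: MOMCl (1.05 equiv), K2CO3 (1.1 equiv), acetone, 0 °C → rt
Reagents that add atoms: chloromethyl methyl ether, COCCl
Why: Williamson-type O-alkylation; the hydroxyl para to the formyl group is the more acidic of the two, so one equivalent of weak base should form and alkylate that phenoxide, the selectivity used for 4-O-alkylation of 3,4-dihydroxybenzaldehydes.

Step 2
Reactants: 2 3-hydroxy-5-methoxy-4-(methoxymethoxy)benzaldehyde
Product: 3 3-hydroxy-2-iodo-5-methoxy-4-(methoxymethoxy)benzaldehyde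
Conditions: ICl (1.1 equiv), pyridine (2 equiv), CH2Cl2, 0 °C → rt
Reagents that add atoms: iodine monochloride, ClI
Why: Electrophilic aromatic iodination directed by the free phenol; as with 3-hydroxy-4-alkoxybenzaldehydes the iodine should enter between the hydroxyl and the formyl group, a carbon that is here also para to the methoxy group, and pyridine takes up the hydrogen chloride so that the methoxymethyl ether survives.

Step 3
Reactants: 3 3-hydroxy-2-iodo-5-methoxy-4-(methoxymethoxy)benzaldehyde
Product: 4 3-(benzyloxy)-2-iodo-5-methoxy-4-(methoxymethoxy)benzaldehyde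
Conditions: BnBr (1.2 equiv), K2CO3, DMF, rt
Reagents that add atoms: benzyl bromide, BrCc1ccccc1
Why: Williamson ether synthesis on the only free phenol; benzyl is chosen because it alone can be removed by hydrogenolysis after the cycloaddition, when the oxygen it masks (later O-1) has to react first.

Step 4
Reactants: 4 3-(benzyloxy)-2-iodo-5-methoxy-4-(methoxymethoxy)benzaldehyde
Product: 6 3-(benzyloxy)-2-iodo-5-methoxy-4-(methoxymethoxy)phenol, via aryl formate 5 (not isolated)
Conditions: mCPBA (1.5 equiv), CH2Cl2, 0 °C → rt; aq. Na2S2O3/NaHCO3 wash; then K2CO3 (cat.), MeOH, rt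
Reagents that add atoms: meta-chloroperbenzoic acid, OOC(=O)c1cccc(Cl)c1
Why: Baeyer–Villiger oxidation of an electron-rich benzaldehyde (Dakin-type), in which the aryl group with a para-alkoxy substituent migrates in preference to hydrogen, followed by methanolysis of the formate; the reducing wash returns any iodine that the peracid has oxidized to the aryl iodide.

Step 5
Reactants: 6 3-(benzyloxy)-2-iodo-5-methoxy-4-(methoxymethoxy)phenol; 7 trichloroethylene
Product: 8 (E)-1,2-dichloroethenyl 3-(benzyloxy)-2-iodo-5-methoxy-4-(methoxymethoxy)phenyl ether
Conditions: K2CO3 (2 equiv), 7 (3 equiv), DMF, 70 °C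
Reagents that add atoms: none
Why: Base-mediated dehydrochlorination of 7 to dichloroacetylene and anti addition of the phenoxide across it, the standard entry to aryl (E)-1,2-dichlorovinyl ethers; carbonate in DMF is enough for a phenol and avoids metal hydrides.

Step 6
Reactants: 8 (E)-1,2-dichloroethenyl 3-(benzyloxy)-2-iodo-5-methoxy-4-(methoxymethoxy)phenyl ether; 9 ethoxyacetylene
Product: 10 (E)-1,2-dichloroethenyl 3-(benzyloxy)-2-(ethoxyethynyl)-5-methoxy-4-(methoxymethoxy)phenyl ether
Conditions: Pd(PPh3)2Cl2 (5 mol %), CuI (10 mol %), Et3N, THF, 9 (3 equiv), rt → 40 °C; chromatography on Et3N-deactivated silica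
Reagents that add atoms: none
Why: Sonogashira coupling of an aryl iodide with a terminal alkynyl ether; zerovalent palladium inserts into the C–I bond much faster than into the vinylic C–Cl bonds, and a tertiary amine is used so that no amine adds to the ynol ether. It must precede step 7 because butyllithium would exchange the iodide.

Step 7
Reactants: 10 (E)-1,2-dichloroethenyl 3-(benzyloxy)-2-(ethoxyethynyl)-5-methoxy-4-(methoxymethoxy)phenyl ether
Product: 13 3-(benzyloxy)-2-(ethoxyethynyl)-5-methoxy-4-(methoxymethoxy)phenyl ethynyl ether, via chloroethynyl ether 11 (not isolated), via lithium acetylide 12 (not isolated)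
Conditions: n-BuLi (2.5 equiv), THF, −78 → −40 °C; MeOH, −78 °C; cold aq. NaHCO3 work-up
Reagents that add atoms: none
Why: Double elimination of a 1,2-dichlorovinyl ether: the first equivalent of butyllithium removes hydrogen chloride to give chloroalkyne 11, the second exchanges chlorine for lithium to give 12, and a cold proton quench gives the terminal alkynyl ether. The internal ynol ether, the benzyl ether and the acetal are inert at low temperature, and 13 is kept cold in solution and used at once.

Step 8
Reactants: 13 3-(benzyloxy)-2-(ethoxyethynyl)-5-methoxy-4-(methoxymethoxy)phenyl ethynyl ether; 9 ethoxyacetylene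
Product: 14 1-(benzyloxy)-7,9-diethoxy-3-methoxy-2-(methoxymethoxy)dibenzofuran
Conditions: [Rh(cod)2]BF4 (10 mol %), rac-BINAP (10 mol %), activated with H2 then kept under Ar; 9 (5 equiv); 13 added over 2 h; CH2Cl2, rt
Reagents that add atoms: none
Why: Proposed new method: a cationic monovalent rhodium centre bound by BINAP should take up the two tethered alkynyl ether units of 13 and couple them oxidatively, which forms the C5a–C9a bond and a trivalent rhodacyclopentadiene fused to the new furan; 9 then inserts and reductive elimination forms the C6–C7 and C8–C9 bonds. The closest known reaction types are the rhodium-catalysed [2+2+2] cycloaddition of phenol-tethered 1,6-diynes with monoalkynes and the head-to-tail cyclotrimerization of aryl ethynyl ethers; what has not been shown is a diyne with an alkoxy group on its far terminus combined with an alkoxyacetylene as the third component. The furan closes in the oxidative coupling, as the five-membered ring of a 1,6-diyne whose O–C4a=C9b tether holds the two triple bonds side by side, and ring D closes in the insertion and reductive elimination. No stereocenter is formed. The step needs crossed reaction over homotrimerization and one orientation of 9: the tether makes the first coupling intramolecular, 13 is added slowly to an excess of 9, and the ethoxy group already on the C-9 terminus of the metallacycle leaves room for the ethoxy-bearing carbon of 9 only next to the unsubstituted C-6 terminus. That orientation also gives the alternating oxygen pattern that polarized ynol ethers prefer. Benzyl, methoxymethyl and methyl ethers should be inert to the catalyst under dry, acid-free conditions.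

Step 9
Reactants: 14 1-(benzyloxy)-7,9-diethoxy-3-methoxy-2-(methoxymethoxy)dibenzofuran
Product: 15 7,9-diethoxy-3-methoxy-2-(methoxymethoxy)dibenzofuran-1-ol
Conditions: H2 (1 atm), 10% Pd/C, EtOAc–EtOH, rt
Reagents that add atoms: none
Why: Catalytic hydrogenolysis of a benzyl aryl ether under neutral conditions; the methoxymethyl, methyl and ethyl ethers and the dibenzofuran are untouched, so O-1 becomes the only free hydroxyl.

Step 10
Reactants: 16 5-bromo-2,4-difluorobenzaldehyde
Product: 17 4,6-difluorobenzene-1,3-dicarbaldehyde
Conditions: Pd(OAc)2 (1 mol %), BuPAd2 (3 mol %), TMEDA, CO/H2 (1:1, 5 bar), toluene, 100 °C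
Reagents that add atoms: carbon monoxide, [C-]#[O+]
Why: Palladium-catalysed reductive carbonylation (formylation) of an aryl bromide with synthesis gas; oxidative addition, CO insertion and hydrogenolysis of the acyl complex give the aldehyde, and the tertiary diamine takes up hydrogen bromide without attacking the activated fluorides.

Step 11
Reactants: 17 4,6-difluorobenzene-1,3-dicarbaldehyde
Product: 18 5-bromo-4,6-difluorobenzene-1,3-dicarbaldehyde
Conditions: NBS (1.2 equiv), conc. H2SO4, 60 °C
Reagents that add atoms: N-bromosuccinimide, O=C1CCC(=O)N1Br
Why: Electrophilic aromatic bromination of a deactivated arene in strong acid; the carbon between the fluorines is the only position ortho to both fluorines and meta to both formyl groups, and it is where the later dioxin bond needs its leaving group.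

Step 12
Reactants: 18 5-bromo-4,6-difluorobenzene-1,3-dicarbaldehyde; 19 3,5-dimethoxyphenol
Product: 20 5-bromo-4-(3,5-dimethoxyphenoxy)-6-fluorobenzene-1,3-dicarbaldehyde
Conditions: 18 (2 equiv), K2CO3 (1.2 equiv), DMF, 0 °C → rt; excess 18 recovered
Reagents that add atoms: none
Why: Nucleophilic aromatic substitution of a fluoride that is ortho to one formyl group and para to the other; 18 has a mirror plane, so either fluoride gives the same product, and the excess of 18 holds back double substitution.

Step 13
Reactants: 15 7,9-diethoxy-3-methoxy-2-(methoxymethoxy)dibenzofuran-1-ol; 20 5-bromo-4-(3,5-dimethoxyphenoxy)-6-fluorobenzene-1,3-dicarbaldehyde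
Product: 21 5-bromo-4-{[7,9-diethoxy-3-methoxy-2-(methoxymethoxy)dibenzofuran-1-yl]oxy}-6-(3,5-dimethoxyphenoxy)benzene-1,3-dicarbaldehyde
Conditions: Cs2CO3 (1.5 equiv), DMF, Ar, rt → 50 °C
Reagents that add atoms: none
Why: Nucleophilic aromatic substitution at the remaining fluoride of 20, still ortho and para to a formyl group; O-1 is the only free hydroxyl of 15, so the protecting pattern decides which ring C oxygen is bonded to this carbon, and with O-2 masked no Smiles rearrangement can move the aryl group. Fluoride leaves far faster than the aryloxy group already on ring B.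

Step 14
Reactants: 21 5-bromo-4-{[7,9-diethoxy-3-methoxy-2-(methoxymethoxy)dibenzofuran-1-yl]oxy}-6-(3,5-dimethoxyphenoxy)benzene-1,3-dicarbaldehyde
Product: 23 5-bromo-4-[(7,9-diethoxy-2-hydroxy-3-methoxydibenzofuran-1-yl)oxy]-6-(3,5-dimethoxyphenoxy)benzene-1,3-diol, via bis-formate 22 (not isolated)
Conditions: mCPBA (3 equiv), CH2Cl2, 0 °C → rt; aq. Na2S2O3/NaHCO3 wash; then HCl (1.25 M in MeOH), 40 °C
Reagents that add atoms: meta-chloroperbenzoic acid, OOC(=O)c1cccc(Cl)c1
Why: Twofold Baeyer–Villiger oxidation (Dakin-type) of aldehydes that each have an aryloxy group ortho and para, then acid-catalysed methanolysis of the two formates and of the methoxymethyl ether in the same pot. The formyl groups have served as activators and become the two hydroxyls of ring B; ring B is now electron-rich, so aryl migration between O-1 and O-2 is no longer possible.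

Step 15
Reactants: 23 5-bromo-4-[(7,9-diethoxy-2-hydroxy-3-methoxydibenzofuran-1-yl)oxy]-6-(3,5-dimethoxyphenoxy)benzene-1,3-diol
Product: 24 7,9-diethoxy-3-methoxydibenzofuran whose O-1 and O-2 are bridged by a 1,2-phenylene bearing hydroxyls at C-4 and C-6 and a 3,5-dimethoxyphenoxy group at C-3 (phenylene C-1 on O-1, C-2 on O-2)
Conditions: CuI (20 mol %), picolinic acid (40 mol %), K3PO4 (3 equiv), degassed DMSO, Ar, 90 °C
Reagents that add atoms: none
Why: Intramolecular Ullmann diaryl ether coupling catalysed by monovalent copper; O-2 is the only hydroxyl that can reach the brominated carbon, through a six-membered ring, so the dioxin can close in one orientation only, with ring A beside O-2.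

Step 16
Reactants: 24 the 7,9-di-O-ethyl tri-O-methyl ether of the target described in step 15
Product: 25 target: 3,7,9-trihydroxydibenzofuran whose O-1 and O-2 are bridged by a 1,2-phenylene bearing hydroxyls at C-4 and C-6 and a 3,5-dihydroxyphenoxy group at C-3 (phenylene C-1 on O-1, C-2 on O-2)
Conditions: BBr3 (12 equiv), CH2Cl2, −78 °C → rt; MeOH then H2O; work-up under Ar
Reagents that add atoms: none
Why: Lewis acid cleavage of alkyl aryl ethers with boron tribromide; the two ethyl and three methyl groups leave as alkyl bromides while the diaryl ether, dioxin and furan C–O bonds, which have no alkyl carbon to attack, stay intact. It is done last because the free heptaphenol is sensitive to air and base.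

## Compound list

1 | 3,4-dihydroxy-5-methoxybenzaldehyde | COc1cc(C=O)cc(O)c1O | starting material
2 | 3-hydroxy-5-methoxy-4-(methoxymethoxy)benzaldehyde | COCOc1c(O)cc(C=O)cc1OC | intermediate
3 | 3-hydroxy-2-iodo-5-methoxy-4-(methoxymethoxy)benzaldehyde | COCOc1c(O)c(I)c(C=O)cc1OC | intermediate
4 | 3-(benzyloxy)-2-iodo-5-methoxy-4-(methoxymethoxy)benzaldehyde | COCOc1c(OCc2ccccc2)c(I)c(C=O)cc1OC | intermediate
5 | 3-(benzyloxy)-2-iodo-5-methoxy-4-(methoxymethoxy)phenyl formate | COCOc1c(OCc2ccccc2)c(I)c(OC=O)cc1OC | intermediate
6 | 3-(benzyloxy)-2-iodo-5-methoxy-4-(methoxymethoxy)phenol | COCOc1c(OCc2ccccc2)c(I)c(O)cc1OC | intermediate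
7 | trichloroethylene | ClC=C(Cl)Cl | starting material
8 | (E)-1,2-dichloroethenyl 3-(benzyloxy)-2-iodo-5-methoxy-4-(methoxymethoxy)phenyl ether | COCOc1c(OCc2ccccc2)c(I)c(O/C(Cl)=C\Cl)cc1OC | intermediate
9 | ethoxyacetylene | C#COCC | starting material
10 | (E)-1,2-dichloroethenyl 3-(benzyloxy)-2-(ethoxyethynyl)-5-methoxy-4-(methoxymethoxy)phenyl ether | COCOc1c(OCc2ccccc2)c(C#COCC)c(O/C(Cl)=C\Cl)cc1OC | intermediate
11 | chloroethynyl 3-(benzyloxy)-2-(ethoxyethynyl)-5-methoxy-4-(methoxymethoxy)phenyl ether | COCOc1c(OCc2ccccc2)c(C#COCC)c(OC#CCl)cc1OC | intermediate
12 | lithium 2-[3-(benzyloxy)-2-(ethoxyethynyl)-5-methoxy-4-(methoxymethoxy)phenoxy]ethynide | COCOc1c(OCc2ccccc2)c(C#COCC)c(OC#C[Li])cc1OC | intermediate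
13 | 3-(benzyloxy)-2-(ethoxyethynyl)-5-methoxy-4-(methoxymethoxy)phenyl ethynyl ether | COCOc1c(OCc2ccccc2)c(C#COCC)c(OC#C)cc1OC | intermediate
14 | 1-(benzyloxy)-7,9-diethoxy-3-methoxy-2-(methoxymethoxy)dibenzofuran | CCOc1cc(OCC)c2c(c1)oc1cc(OC)c(OCOC)c(OCc3ccccc3)c12 | intermediate
15 | 7,9-diethoxy-3-methoxy-2-(methoxymethoxy)dibenzofuran-1-ol | CCOc1cc(OCC)c2c(c1)oc1cc(OC)c(OCOC)c(O)c12 | intermediate
16 | 5-bromo-2,4-difluorobenzaldehyde | O=Cc1cc(Br)c(F)cc1F | starting material
17 | 4,6-difluorobenzene-1,3-dicarbaldehyde | O=Cc1cc(C=O)c(F)cc1F | intermediate
18 | 5-bromo-4,6-difluorobenzene-1,3-dicarbaldehyde | O=Cc1cc(C=O)c(F)c(Br)c1F | intermediate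
19 | 3,5-dimethoxyphenol | COc1cc(O)cc(OC)c1 | starting material
20 | 5-bromo-4-(3,5-dimethoxyphenoxy)-6-fluorobenzene-1,3-dicarbaldehyde | O=Cc1cc(C=O)c(Oc2cc(OC)cc(OC)c2)c(Br)c1F | intermediate
21 | 5-bromo-4-{[7,9-diethoxy-3-methoxy-2-(methoxymethoxy)dibenzofuran-1-yl]oxy}-6-(3,5-dimethoxyphenoxy)benzene-1,3-dicarbaldehyde | CCOc1cc(OCC)c2c(c1)oc1cc(OC)c(OCOC)c(Oc3c(C=O)cc(C=O)c(Oc4cc(OC)cc(OC)c4)c3Br)c12 | intermediate
22 | 5-bromo-4-{[7,9-diethoxy-3-methoxy-2-(methoxymethoxy)dibenzofuran-1-yl]oxy}-6-(3,5-dimethoxyphenoxy)-1,3-phenylene diformate | CCOc1cc(OCC)c2c(c1)oc1cc(OC)c(OCOC)c(Oc3c(OC=O)cc(OC=O)c(Oc4cc(OC)cc(OC)c4)c3Br)c12 | intermediate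
23 | 5-bromo-4-[(7,9-diethoxy-2-hydroxy-3-methoxydibenzofuran-1-yl)oxy]-6-(3,5-dimethoxyphenoxy)benzene-1,3-diol | CCOc1cc(OCC)c2c(c1)oc1cc(OC)c(O)c(Oc3c(O)cc(O)c(Oc4cc(OC)cc(OC)c4)c3Br)c12 | intermediate
24 | 7,9-di-O-ethyl tri-O-methyl ether of the target (ethyl on the ring D oxygens; methyl on O-3 of ring C and on both ring A oxygens; ring B hydroxyls free) | COc1cc(OC)cc(Oc2c(O)cc(O)c3c2Oc2c(OC)cc4oc5cc(OCC)cc(OCC)c5c4c2O3)c1 | intermediate
25 | target heptaphenol (dibenzofuran-fused dibenzo-p-dioxin with a 3,5-dihydroxyphenoxy group on ring B) | Oc1cc(O)cc(Oc2c(O)cc(O)c3c2Oc2c(O)cc4oc5cc(O)cc(O)c5c4c2O3)c1 | target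

## Step count and least certain steps

Total: 16 steps, 13 in the main line (steps 1–9 and 13–16) and 3 in the ring A–ring B branch (steps 10–12). Longest linear sequence: 13 steps.

Step 8 (key step).
- What may go wrong: homotrimerization of 9 and oligomerization of 13 may outrun the crossed cycloaddition. The two ynol ethers may be hydrated or protonated by the Lewis acidic cation, and 9 may insert in the wrong orientation.
- Fallback with known chemistry, from 6 back to 14: Chan–Lam O-arylation of 6 with (3,5-diethoxyphenyl)boronic acid (Cu(OAc)2, pyridine, molecular sieves, CH2Cl2, air, rt) keeps the aryl iodide and gives 1-(benzyloxy)-3-(3,5-diethoxyphenoxy)-2-iodo-5-methoxy-6-(methoxymethoxy)benzene F1. Intramolecular palladium-catalysed direct arylation (Pd(OAc)2, PCy3·HBF4, K2CO3, DMA, 130 °C) then closes the furan. The two C–H bonds ortho to the ether oxygen of the diethoxyphenyl ring are equivalent and each lies between two oxygens, so only 14 can form. The rest of the route is unchanged.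

Step 15.
- What may go wrong: oxidative addition of copper into a bromide flanked by two aryloxy groups on a ring that carries two phenoxides may be slow. Air oxidation of the triphenolate and loss of bromine by reduction can then take over.
- Fallback, from 21 back to 25: Baeyer–Villiger oxidation of 21 with a basic methanolysis (K2CO3, MeOH) keeps the acetal and gives 5-bromo-4-{[7,9-diethoxy-3-methoxy-2-(methoxymethoxy)dibenzofuran-1-yl]oxy}-6-(3,5-dimethoxyphenoxy)benzene-1,3-diol F2. Methylation (MeI, K2CO3, acetone) gives 1-[2-bromo-3-(3,5-dimethoxyphenoxy)-4,6-dimethoxyphenoxy]-7,9-diethoxy-3-methoxy-2-(methoxymethoxy)dibenzofuran F3. Acid methanolysis frees O-2 and gives 1-[2-bromo-3-(3,5-dimethoxyphenoxy)-4,6-dimethoxyphenoxy]-7,9-diethoxy-3-methoxydibenzofuran-2-ol F4. With a single phenol left, the ring is closed by palladium-catalysed C–O coupling (Pd2(dba)3, t-BuXPhos, K3PO4, toluene, 100 °C) to the di-O-ethyl penta-O-methyl ether of the target F5. Boron tribromide as in step 16 then gives 25.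

Step 13.
- What may go wrong: both partners are doubly ortho-substituted at the reacting atoms (O-1 sits in the bay beside the C-9 ethoxy group, and the fluoride lies between a formyl group and bromine). Substitution may therefore be slow, and oxidation of the phenoxide or exchange of the aryloxy group on ring B may compete.
- Fallback, from 15 back to 21: the order of assembly is changed. 15 is first joined to the more electrophilic difluoride 18, used in large excess (Cs2CO3, DMF), to give 5-bromo-4-{[7,9-diethoxy-3-methoxy-2-(methoxymethoxy)dibenzofuran-1-yl]oxy}-6-fluorobenzene-1,3-dicarbaldehyde F6. The unhindered phenol 19 then displaces the last fluoride (K2CO3, DMF) and gives 21.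

Step 7.
- What may go wrong: the terminal aryl ethynyl ether may be lost by oligomerization or by hydration to an aryl acetate during work-up and concentration.
- Fallback, from 10 back to 13: the lithium acetylide 12 is quenched with triisopropylsilyl chloride instead of methanol, which gives the storable 3-(benzyloxy)-2-(ethoxyethynyl)-5-methoxy-4-(methoxymethoxy)phenyl (triisopropylsilyl)ethynyl ether F7. Fluoride (TBAF, wet THF, −20 °C) releases 13 immediately before step 8.

## Further compounds

F1 | step 8 | 1-(benzyloxy)-3-(3,5-diethoxyphenoxy)-2-iodo-5-methoxy-6-(methoxymethoxy)benzene | CCOc1cc(OCC)cc(Oc2cc(OC)c(OCOC)c(OCc3ccccc3)c2I)c1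
F2 | step 15 | 5-bromo-4-{[7,9-diethoxy-3-methoxy-2-(methoxymethoxy)dibenzofuran-1-yl]oxy}-6-(3,5-dimethoxyphenoxy)benzene-1,3-diol | CCOc1cc(OCC)c2c(c1)oc1cc(OC)c(OCOC)c(Oc3c(O)cc(O)c(Oc4cc(OC)cc(OC)c4)c3Br)c12
F3 | step 15 | 1-[2-bromo-3-(3,5-dimethoxyphenoxy)-4,6-dimethoxyphenoxy]-7,9-diethoxy-3-methoxy-2-(methoxymethoxy)dibenzofuran | CCOc1cc(OCC)c2c(c1)oc1cc(OC)c(OCOC)c(Oc3c(OC)cc(OC)c(Oc4cc(OC)cc(OC)c4)c3Br)c12
F4 | step 15 | 1-[2-bromo-3-(3,5-dimethoxyphenoxy)-4,6-dimethoxyphenoxy]-7,9-diethoxy-3-methoxydibenzofuran-2-ol | CCOc1cc(OCC)c2c(c1)oc1cc(OC)c(O)c(Oc3c(OC)cc(OC)c(Oc4cc(OC)cc(OC)c4)c3Br)c12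
F5 | step 15 | di-O-ethyl penta-O-methyl ether of the target (ethyl on the ring D oxygens, methyl on all other hydroxyl oxygens) | COc1cc(OC)cc(Oc2c(OC)cc(OC)c3c2Oc2c(OC)cc4oc5cc(OCC)cc(OCC)c5c4c2O3)c1
F6 | step 13 | 5-bromo-4-{[7,9-diethoxy-3-methoxy-2-(methoxymethoxy)dibenzofuran-1-yl]oxy}-6-fluorobenzene-1,3-dicarbaldehyde | CCOc1cc(OCC)c2c(c1)oc1cc(OC)c(OCOC)c(Oc3c(C=O)cc(C=O)c(F)c3Br)c12
F7 | step 7 | 3-(benzyloxy)-2-(ethoxyethynyl)-5-methoxy-4-(methoxymethoxy)phenyl (triisopropylsilyl)ethynyl ether | COCOc1c(OCc2ccccc2)c(C#COCC)c(OC#C[Si](C(C)C)(C(C)C)C(C)C)cc1OC
A1 | alternative 1 | 2-(3,5-dimethoxyphenoxy)-5-ethoxy-3-isopropoxy-4-(triethylsilyloxy)phenol | CCOc1cc(O)c(Oc2cc(OC)cc(OC)c2)c(OC(C)C)c1O[Si](CC)(CC)CC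
A2 | alternative 1 | 3-(3,5-dimethoxyphenoxy)-4-isopropoxycyclobut-3-ene-1,2-dione | CC(C)OC1=C(Oc2cc(OC)cc(OC)c2)C(=O)C1=O
A3 | alternative 1 | 2-(3,5-dimethoxyphenoxy)-4-(1-ethoxyethenyl)-3-isopropoxy-4-(triethylsilyloxy)cyclobut-2-en-1-one | CCOC(=C)C1(O[Si](CC)(CC)CC)C(OC(C)C)=C(Oc2cc(OC)cc(OC)c2)C1=O
A4 | alternative 2 | 1,3-dimethoxydibenzofuran-2,7,9-triol | COc1cc2oc3cc(O)cc(O)c3c2c(OC)c1O
A5 | alternative 2 | 2,6-dimethoxy-1,4-benzoquinone | COC1=CC(=O)C=C(OC)C1=O
A6 | alternative 2 | phloroglucinol (benzene-1,3,5-triol) | Oc1cc(O)cc(O)c1
A7 | alternative 3 | 2-(2-benzyloxy-4,5,6-trimethoxyphenyl)benzene-1,3,5-triol | COc1cc(OCc2ccccc2)c(-c2c(O)cc(O)cc2O)c(OC)c1OC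
A8 | alternative 3 | methyl 6-(2-benzyloxy-4,5,6-trimethoxyphenyl)-3,5-dioxohexanoate | COC(=O)CC(=O)CC(=O)Cc1c(OCc2ccccc2)cc(OC)c(OC)c1OC
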